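**Plan**
- Cuts: the ring B–ring C biaryl bond; the O1–C2 bond of the tetrahydrofuran (C2 carries ring B); the C4–C4a bond of the tetralin (C4 carries ring C, ring E is the fused arene); and, in each half, the two ArCH2–C bonds flanking the C(OH)–CH pair.
- Forward: one (S)-malate-derived dioxolanone carrying the bromovanillyl unit is benzylated with either the ring E or the ring A bromide and reduced, giving two open triols.
- The ring E triol is closed to the tetralin first (quinone methide, then acid), borylated and joined to the ring A/B triol by Suzuki coupling; the tetrahydrofuran is closed last and the phenols are then freed.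
- Enabling feature: tetrahydrofuran C2 is a benzylic carbon para to the only free phenol (ring B), so oxidation gives a para-quinone methide whose exocyclic carbon is attacked by the C5 hydroxyl.
- Stereochemistry: tetrahydrofuran C4/C3 and tetralin C2/C3 come from the (S)-malate centre (anti Fráter–Seebach alkylation, then retentive alkylation of the cis pivalaldehyde dioxolanone); tetrahydrofuran C2 and tetralin C4 are set trans to the neighbouring CH2OH in the two ring closures.

Key step: step 21

Remark: 5-bromovanillin, diisopropyl (S)-malate, 4-(benzyloxy)-3-methoxybenzyl alcohol and isovanillin are taken as purchased; locants used are tetrahydrofuran O1, C2 (ring B), C3 (CH2OH), C4 (OH, ring A benzyl), C5, and tetralin C1 (CH2), C2 (OH, CH2OH), C3 (CH2OH), C4 (ring C), with ring D the saturated ring and ring E the fused arene.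

**Route**

Step 1
Reactants: 1 5-bromovanillin
Product: 2 4-(allyloxy)-3-bromo-5-methoxybenzaldehyde
Conditions: allyl bromide, K2CO3, DMF, rt
Reagents that add atoms: allyl bromide, C=CCBr
Why: Williamson etherification of the acidic ortho-bromophenol should give the allyl ether, a group that survives the later amide bases, acid and hydride and is removed by zerovalent palladium without loss of the aryl bromide.

Step 2
Reactants: 2 4-(allyloxy)-3-bromo-5-methoxybenzaldehyde
Product: 3 [4-(allyloxy)-3-bromo-5-methoxyphenyl]methanol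
Conditions: NaBH4, MeOH, 0 °C
Reagents that add atoms: none
Why: Borohydride reduction of the aryl aldehyde to the benzylic alcohol leaves the aryl bromide and the allyl ether untouched.

Step 3
Reactants: 3 [4-(allyloxy)-3-bromo-5-methoxyphenyl]methanol
Product: 4 4-(allyloxy)-3-bromo-5-methoxybenzyl bromide
Conditions: PBr3, CH2Cl2, 0 °C
Reagents that add atoms: phosphorus tribromide, BrP(Br)Br
Why: PBr3 converts the primary benzylic alcohol into the bromide through its phosphite ester (SN2 displacement by bromide).

Step 4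
Reactants: 5 diisopropyl (S)-malate; 4 4-(allyloxy)-3-bromo-5-methoxybenzyl bromide
Product: 6 diisopropyl (2S,3R)-3-[4-(allyloxy)-3-bromo-5-methoxybenzyl]-2-hydroxybutanedioate
Conditions: LiN(SiMe3)2 (2.2 equiv), THF, −78 to −20 °C; then 4, −78 to −10 °C; aq. NH4Cl
Reagents that add atoms: none
Why: Fráter–Seebach alkylation: the chelated dilithium alkoxide enolate of the malate should be alkylated at C3 anti to the C2 oxygen, which sets the (3R) centre relative to the purchased (2S) centre, and the minor syn isomer is removed by chromatography.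

Step 5
Reactants: 6 diisopropyl (2S,3R)-3-[4-(allyloxy)-3-bromo-5-methoxybenzyl]-2-hydroxybutanedioate
Product: 7 (2S,3R)-3-[4-(allyloxy)-3-bromo-5-methoxybenzyl]-2-hydroxybutanedioic acid
Conditions: KOH, H2O/1,4-dioxane, rt to 50 °C; then HCl to pH 1
Reagents that add atoms: potassium hydroxide (hydroxide oxygen ends in each carboxyl group), [K+].[OH-]
Why: Saponification of both isopropyl esters, in which the C3 centre is shielded from epimerisation once its carboxylate has formed, followed by acidification to the diacid.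

Step 6
Reactants: 7 (2S,3R)-3-[4-(allyloxy)-3-bromo-5-methoxybenzyl]-2-hydroxybutanedioic acid
Product: 8 (2R)-3-[4-(allyloxy)-3-bromo-5-methoxyphenyl]-2-[(2S,4S)-2-tert-butyl-5-oxo-1,3-dioxolan-4-yl]propanoic acid (cis dioxolanone)
Conditions: t-BuCHO, TsOH·H2O (cat.), H2SO4 (cat.), pentane/CH2Cl2, reflux, water separator
Reagents that add atoms: pivalaldehyde, CC(C)(C)C=O
Why: Seebach acetalisation of the alpha-hydroxy acid with pivalaldehyde should give the five-membered dioxolanone, in which the thermodynamically preferred cis arrangement of tert-butyl group and side chain fixes the new acetal centre as (2S), and the isomer is purified by crystallisation.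

Step 7
Reactants: 9 4-(benzyloxy)-3-methoxybenzyl alcohol
Product: 10 4-(benzyloxy)-3-methoxybenzyl bromide
Conditions: PBr3, Et2O, 0 °C
Reagents that add atoms: phosphorus tribromide, BrP(Br)Br
Why: PBr3 bromination of the primary benzylic alcohol, the electron-rich bromide being used directly.

Step 8
Reactants: 8 cis dioxolanone acid; 10 4-(benzyloxy)-3-methoxybenzyl bromide
Product: 11 (2R)-3-[4-(allyloxy)-3-bromo-5-methoxyphenyl]-2-[(2S,4S)-4-[4-(benzyloxy)-3-methoxybenzyl]-2-tert-butyl-5-oxo-1,3-dioxolan-4-yl]propanoic acid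
Conditions: LiN(SiMe3)2 (2.2 equiv), THF, −78 °C; then 10, −78 to −20 °C; aq. citric acid
Reagents that add atoms: none
Why: Seebach alkylation with self-regeneration of the stereocentre: the carboxylate/dioxolanone enolate dianion should be benzylated on the face trans to the tert-butyl group, so the ring E benzyl group replaces the former carbinol hydrogen with retention and sets the tetrasubstituted centre (future tetralin C2).

Step 9
Reactants: 11 ring E-benzylated dioxolanone acid
Product: 12 (2S,3S)-3-[4-(allyloxy)-3-bromo-5-methoxybenzyl]-2-[4-(benzyloxy)-3-methoxybenzyl]butane-1,2,4-triol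
Conditions: LiAlH4, THF, 0 °C to rt; aq. NaOH work-up
Reagents that add atoms: none
Why: LiAlH4 reduces the carboxylic acid and the dioxolanone carbonyl (the acetal collapses and its pivalaldehyde is reduced to neopentyl alcohol), which should give the triol with both centres intact since neither can enolise under these conditions.

Step 10
Reactants: 12 allyl-protected ring C/E triol
Product: 13 (2S,3S)-2-[4-(benzyloxy)-3-methoxybenzyl]-3-(3-bromo-4-hydroxy-5-methoxybenzyl)butane-1,2,4-triol
Conditions: Pd(PPh3)4 (5 mol %), morpholine, THF, rt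
Reagents that add atoms: none
Why: Tsuji–Trost deallylation: zerovalent palladium ionises the aryl allyl ether and morpholine traps the allyl fragment, while oxidative addition into the electron-rich aryl bromide is negligible at room temperature.

Step 11
Reactants: 13 ring C bromophenol triol
Product: 16 (2S,3S,4S)-6-(benzyloxy)-4-(3-bromo-4-hydroxy-5-methoxyphenyl)-2,3-bis(hydroxymethyl)-7-methoxy-1,2,3,4-tetrahydronaphthalen-2-ol, via ring C quinone methide 14 (not isolated), via bromophenol tetrahydrofuran 15 (not isolated)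
Conditions: DDQ (1.0 equiv), CH2Cl2/1,4-dioxane, 0 °C; then CF3CO2H, 0 °C to rt; aq. NaHCO3
Reagents that add atoms: none
Why: DDQ dehydrogenates the only 4-alkylphenol (ring C) to the para-quinone methide 14, which the hydroxymethyl on the quaternary carbon captures to give 15, and CF3CO2H then reopens this benzylic ether to a cation that ring E attacks para to its methoxy group (intramolecular Friedel–Crafts alkylation, the olivil-to-cycloolivil rearrangement type), the aryl group taking the equatorial position trans to the C3 hydroxymethyl and so setting C4 as (S).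

Step 12
Reactants: 16 tetralin bromophenol
Product: 17 (2S,3S,4S)-6-(benzyloxy)-4-[4-(benzyloxy)-3-bromo-5-methoxyphenyl]-2,3-bis(hydroxymethyl)-7-methoxy-1,2,3,4-tetrahydronaphthalen-2-ol
Conditions: BnBr, K2CO3, DMF, rt
Reagents that add atoms: benzyl bromide, BrCc1ccccc1
Why: Williamson etherification in which K2CO3 deprotonates only the phenol, so the benzyl group should go on the ring C oxygen and not on the aliphatic hydroxyls.

Step 13
Reactants: 17 tetralin aryl bromide
Product: 18 (2S,3S,4S)-6-(benzyloxy)-4-[4-(benzyloxy)-3-methoxy-5-(4,4,5,5-tetramethyl-1,3,2-dioxaborolan-2-yl)phenyl]-2,3-bis(hydroxymethyl)-7-methoxy-1,2,3,4-tetrahydronaphthalen-2-ol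
Conditions: B2pin2, Pd(dppf)Cl2 (5 mol %), KOAc, 1,4-dioxane, 90 °C
Reagents that add atoms: bis(pinacolato)diboron, CC1(C)OB(OC1(C)C)B2OC(C)(C)C(C)(C)O2
Why: Miyaura borylation of the aryl bromide with zerovalent palladium formed in situ, in which KOAc is too weak a base to start Suzuki homocoupling and free hydroxyls are tolerated.

Step 14
Reactants: 19 isovanillin
Product: 20 5-formyl-2-methoxyphenyl 4-methylbenzenesulfonate
Conditions: TsCl, Et3N, DMAP (cat.), CH2Cl2, 0 °C to rt
Reagents that add atoms: 4-toluenesulfonyl chloride, Cc1ccc(S(=O)(=O)Cl)cc1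
Why: Sulfonylation of the phenol gives a tosylate that is stable to LiAlH4, amide bases and palladium catalysis and later makes ring A too electron-poor to attack a quinone methide.

Step 15
Reactants: 20 5-formyl-2-methoxyphenyl 4-methylbenzenesulfonate
Product: 21 5-(hydroxymethyl)-2-methoxyphenyl 4-methylbenzenesulfonate
Conditions: NaBH4, MeOH/THF, 0 °C
Reagents that add atoms: none
Why: Borohydride reduction of the aldehyde, to which aryl sulfonate esters are inert.

Step 16
Reactants: 21 5-(hydroxymethyl)-2-methoxyphenyl 4-methylbenzenesulfonate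
Product: 22 5-(bromomethyl)-2-methoxyphenyl 4-methylbenzenesulfonate
Conditions: PBr3, CH2Cl2, 0 °C
Reagents that add atoms: phosphorus tribromide, BrP(Br)Br
Why: PBr3 bromination of the primary benzylic alcohol through its phosphite ester.

Step 17
Reactants: 8 cis dioxolanone acid; 22 5-(bromomethyl)-2-methoxyphenyl 4-methylbenzenesulfonate
Product: 23 (2R)-3-[4-(allyloxy)-3-bromo-5-methoxyphenyl]-2-[(2S,4S)-2-tert-butyl-4-[4-methoxy-3-(tosyloxy)benzyl]-5-oxo-1,3-dioxolan-4-yl]propanoic acid
Conditions: LiN(SiMe3)2 (2.2 equiv), THF, −78 °C; then 22, −78 to −20 °C; aq. citric acid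
Reagents that add atoms: none
Why: The same Seebach alkylation as in step 8, in which attack trans to the tert-butyl group should install the ring A benzyl group with retention and set the future tetrahydrofuran C4, the aryl tosylate being inert to the enolate at −78 °C.

Step 18
Reactants: 23 ring A-benzylated dioxolanone acid
Product: 24 (2S,3S)-3-[4-(allyloxy)-3-bromo-5-methoxybenzyl]-2-[4-methoxy-3-(tosyloxy)benzyl]butane-1,2,4-triol
Conditions: LiAlH4, THF, 0 °C to rt; aq. NaOH work-up
Reagents that add atoms: none
Why: LiAlH4 reduction of acid and dioxolanone as in step 9, which aryl sulfonate esters, the aryl bromide and the allyl ether should withstand at this temperature.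

Step 19
Reactants: 24 allyl-protected ring A/B triol
Product: 25 (2S,3S)-3-(3-bromo-4-hydroxy-5-methoxybenzyl)-2-[4-methoxy-3-(tosyloxy)benzyl]butane-1,2,4-triol
Conditions: Pd(PPh3)4 (5 mol %), morpholine, THF, rt
Reagents that add atoms: none
Why: Tsuji–Trost deallylation as in step 10, in which neither the aryl tosylate nor the aryl bromide reacts with zerovalent palladium and PPh3 at room temperature.

Step 20
Reactants: 18 tetralin arylboronate; 25 ring B bromophenol triol
Product: 26 open-chain biaryl precursor (ring B phenol free, ring A tosylate, rings C and E benzyl ethers)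
Conditions: Pd(dppf)Cl2 (5 mol %), K3PO4, 1,4-dioxane/H2O, 80 °C
Reagents that add atoms: none
Why: Suzuki–Miyaura coupling in which oxidative addition occurs at the C–Br bond of ring B (aryl tosylates are inert to this catalyst), free ortho-bromophenols are competent partners, and the biaryl formed has only one ortho oxygen on each ring.

Step 21
Reactants: 26 open-chain biaryl precursor
Product: 28 tetrahydrofuran-closed dimer (ring A tosylate, two benzyl ethers), via ring B quinone methide 27 (not isolated)
Conditions: DDQ (1.05 equiv), CH2Cl2/1,4-dioxane, 0 °C to rt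
Reagents that add atoms: none
Why: DDQ takes two electrons and a benzylic hydrogen from the 2-aryl-6-methoxy-4-alkylphenol of ring B to give the para-quinone methide 27, and the primary hydroxyl on the quaternary carbon adds to its exocyclic carbon (oxa-1,6-conjugate addition), which forms O1–C2 and restores the aromatic ring. The closest known reaction type is the oxidative cyclisation of 4-hydroxyphenyl alkanols to 2-aryl cyclic ethers through quinone methides. The tetrahydrofuran closes in the 5-exo-trig mode, whereas the tertiary hydroxyl and the C3 hydroxymethyl could only give four-membered rings. The new centre C2 (S) is controlled by the adjacent C3 centre: in the envelope transition state the arylidene and the C3 hydroxymethyl both lie pseudo-equatorial, and because the addition is reversible under the weakly acidic conditions the trans isomer is also the thermodynamic one. The step needs oxidation at ring B only and O- rather than C-capture of the quinone methide: ring B holds the only free phenol (rings C and E are benzyl ethers, ring A is a tosylate), one equivalent of oxidant at 0 °C should leave the ether-type benzylic positions alone, and the electron-poor tosylated ring A cannot close a tetralin by Friedel–Crafts attack.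

Step 22
Reactants: 28 tetrahydrofuran-closed dimer
Product: 29 tetrahydrofuran dimer with free ring A phenol and two benzyl ethers
Conditions: Mg turnings, MeOH, rt, ultrasound; aq. NH4Cl
Reagents that add atoms: none
Why: Reductive cleavage of the aryl sulfonate S–O bond by electron transfer from magnesium in methanol should free the ring A phenol at room temperature, without the hot hydroxide that could reopen the tetrahydrofuran through the ring B phenoxide, and leaves the benzyl ethers in place.

Step 23
Reactants: 29 bis(benzyl ether)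
Product: 30 CNP0252244.1
Conditions: H2 (1 atm), 10% Pd/C, EtOAc/MeOH, rt
Reagents that add atoms: none
Why: Hydrogenolysis of the two aryl benzyl ethers over palladium is much faster than cleavage of the cyclic benzylic C2–O1 ether in a neutral solvent, so stopping after two equivalents of hydrogen should give the target.

**Compound list**

1 | 5-bromovanillin | COc1cc(C=O)cc(Br)c1O | starting material
2 | 4-(allyloxy)-3-bromo-5-methoxybenzaldehyde | COc1cc(C=O)cc(Br)c1OCC=C | intermediate
3 | [4-(allyloxy)-3-bromo-5-methoxyphenyl]methanol | COc1cc(CO)cc(Br)c1OCC=C | intermediate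
4 | 4-(allyloxy)-3-bromo-5-methoxybenzyl bromide | COc1cc(CBr)cc(Br)c1OCC=C | intermediate
5 | diisopropyl (S)-malate | CC(C)OC(=O)C[C@H](O)C(=O)OC(C)C | starting material
6 | diisopropyl (2S,3R)-3-[4-(allyloxy)-3-bromo-5-methoxybenzyl]-2-hydroxybutanedioate | CC(C)OC(=O)[C@H](Cc1cc(OC)c(OCC=C)c(Br)c1)[C@H](O)C(=O)OC(C)C | intermediate
7 | (2S,3R)-3-[4-(allyloxy)-3-bromo-5-methoxybenzyl]-2-hydroxybutanedioic acid | OC(=O)[C@H](Cc1cc(OC)c(OCC=C)c(Br)c1)[C@H](O)C(=O)O | intermediate
8 | (2R)-3-[4-(allyloxy)-3-bromo-5-methoxyphenyl]-2-[(2S,4S)-2-tert-butyl-5-oxo-1,3-dioxolan-4-yl]propanoic acid | OC(=O)[C@H](Cc1cc(OC)c(OCC=C)c(Br)c1)[C@@H]2O[C@H](C(C)(C)C)OC2=O | intermediate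
9 | 4-(benzyloxy)-3-methoxybenzyl alcohol | COc1cc(CO)ccc1OCc2ccccc2 | starting material
10 | 4-(benzyloxy)-3-methoxybenzyl bromide | COc1cc(CBr)ccc1OCc2ccccc2 | intermediate
11 | (2R)-3-[4-(allyloxy)-3-bromo-5-methoxyphenyl]-2-[(2S,4S)-4-[4-(benzyloxy)-3-methoxybenzyl]-2-tert-butyl-5-oxo-1,3-dioxolan-4-yl]propanoic acid | OC(=O)[C@H](Cc1cc(OC)c(OCC=C)c(Br)c1)[C@]2(Cc3ccc(OCc4ccccc4)c(OC)c3)O[C@H](C(C)(C)C)OC2=O | intermediate
12 | (2S,3S)-3-[4-(allyloxy)-3-bromo-5-methoxybenzyl]-2-[4-(benzyloxy)-3-methoxybenzyl]butane-1,2,4-triol | OC[C@H](Cc1cc(OC)c(OCC=C)c(Br)c1)[C@](O)(CO)Cc2ccc(OCc3ccccc3)c(OC)c2 | intermediate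
13 | (2S,3S)-2-[4-(benzyloxy)-3-methoxybenzyl]-3-(3-bromo-4-hydroxy-5-methoxybenzyl)butane-1,2,4-triol | OC[C@H](Cc1cc(OC)c(O)c(Br)c1)[C@](O)(CO)Cc2ccc(OCc3ccccc3)c(OC)c2 | intermediate
14 | ring C para-quinone methide of 13 (4-alkylidene-2-bromo-6-methoxycyclohexa-2,5-dienone; alkene geometry not defined) | OC[C@H](C=C1C=C(OC)C(=O)C(Br)=C1)[C@](O)(CO)Cc2ccc(OCc3ccccc3)c(OC)c2 | intermediate (not isolated)
15 | (3S,4R,5S)-3-[4-(benzyloxy)-3-methoxybenzyl]-5-(3-bromo-4-hydroxy-5-methoxyphenyl)-4-(hydroxymethyl)oxolan-3-ol | COc1cc(C[C@@]2(O)CO[C@H](c3cc(OC)c(O)c(Br)c3)[C@H]2CO)ccc1OCc4ccccc4 | intermediate (not isolated)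
16 | (2S,3S,4S)-6-(benzyloxy)-4-(3-bromo-4-hydroxy-5-methoxyphenyl)-2,3-bis(hydroxymethyl)-7-methoxy-1,2,3,4-tetrahydronaphthalen-2-ol | COc1cc([C@H]2c3cc(OCc4ccccc4)c(OC)cc3C[C@@](O)(CO)[C@@H]2CO)cc(Br)c1O | intermediate
17 | (2S,3S,4S)-6-(benzyloxy)-4-[4-(benzyloxy)-3-bromo-5-methoxyphenyl]-2,3-bis(hydroxymethyl)-7-methoxy-1,2,3,4-tetrahydronaphthalen-2-ol | COc1cc([C@H]2c3cc(OCc4ccccc4)c(OC)cc3C[C@@](O)(CO)[C@@H]2CO)cc(Br)c1OCc5ccccc5 | intermediate
18 | (2S,3S,4S)-6-(benzyloxy)-4-[4-(benzyloxy)-3-methoxy-5-(4,4,5,5-tetramethyl-1,3,2-dioxaborolan-2-yl)phenyl]-2,3-bis(hydroxymethyl)-7-methoxy-1,2,3,4-tetrahydronaphthalen-2-ol | COc1cc([C@H]2c3cc(OCc4ccccc4)c(OC)cc3C[C@@](O)(CO)[C@@H]2CO)cc(B6OC(C)(C)C(C)(C)O6)c1OCc5ccccc5 | intermediate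
19 | isovanillin | COc1ccc(C=O)cc1O | starting material
20 | 5-formyl-2-methoxyphenyl 4-methylbenzenesulfonate | COc1ccc(C=O)cc1OS(=O)(=O)c2ccc(C)cc2 | intermediate
21 | 5-(hydroxymethyl)-2-methoxyphenyl 4-methylbenzenesulfonate | COc1ccc(CO)cc1OS(=O)(=O)c2ccc(C)cc2 | intermediate
22 | 5-(bromomethyl)-2-methoxyphenyl 4-methylbenzenesulfonate | COc1ccc(CBr)cc1OS(=O)(=O)c2ccc(C)cc2 | intermediate
23 | (2R)-3-[4-(allyloxy)-3-bromo-5-methoxyphenyl]-2-[(2S,4S)-2-tert-butyl-4-[4-methoxy-3-(tosyloxy)benzyl]-5-oxo-1,3-dioxolan-4-yl]propanoic acid | OC(=O)[C@H](Cc1cc(OC)c(OCC=C)c(Br)c1)[C@]2(Cc3ccc(OC)c(OS(=O)(=O)c4ccc(C)cc4)c3)O[C@H](C(C)(C)C)OC2=O | intermediate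
24 | (2S,3S)-3-[4-(allyloxy)-3-bromo-5-methoxybenzyl]-2-[4-methoxy-3-(tosyloxy)benzyl]butane-1,2,4-triol | COc1ccc(C[C@@](O)(CO)[C@H](CO)Cc2cc(OC)c(OCC=C)c(Br)c2)cc1OS(=O)(=O)c3ccc(C)cc3 | intermediate
25 | (2S,3S)-3-(3-bromo-4-hydroxy-5-methoxybenzyl)-2-[4-methoxy-3-(tosyloxy)benzyl]butane-1,2,4-triol | COc1ccc(C[C@@](O)(CO)[C@H](CO)Cc2cc(OC)c(O)c(Br)c2)cc1OS(=O)(=O)c3ccc(C)cc3 | intermediate
26 | open-chain biaryl precursor: triol 25 with the ring B bromine replaced by ring C of the (2S,3S,4S)-tetralin of 17 (ring B phenol free, ring A tosylate, ring C and ring E benzyl ethers) | COc1ccc(C[C@@](O)(CO)[C@H](CO)Cc2cc(OC)c(O)c(-c3cc([C@H]4c5cc(OCc6ccccc6)c(OC)cc5C[C@@](O)(CO)[C@@H]4CO)cc(OC)c3OCc7ccccc7)c2)cc1OS(=O)(=O)c8ccc(C)cc8 | intermediate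
27 | ring B para-quinone methide of 26 (alkene geometry not defined) | COc1ccc(C[C@@](O)(CO)[C@H](CO)C=C2C=C(OC)C(=O)C(c3cc([C@H]4c5cc(OCc6ccccc6)c(OC)cc5C[C@@](O)(CO)[C@@H]4CO)cc(OC)c3OCc7ccccc7)=C2)cc1OS(=O)(=O)c8ccc(C)cc8 | intermediate (not isolated)
28 | tetrahydrofuran-closed dimer, (2S,3R,4S) in the tetrahydrofuran and (2S,3S,4S) in the tetralin, ring A tosylate, ring C and ring E benzyl ethers | COc1ccc(C[C@@]2(O)CO[C@H](c3cc(OC)c(O)c(-c4cc([C@H]5c6cc(OCc7ccccc7)c(OC)cc6C[C@@](O)(CO)[C@@H]5CO)cc(OC)c4OCc8ccccc8)c3)[C@H]2CO)cc1OS(=O)(=O)c9ccc(C)cc9 | intermediate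
29 | 28 without the tosyl group (ring A phenol free, ring C and ring E benzyl ethers) | COc1ccc(C[C@@]2(O)CO[C@H](c3cc(OC)c(O)c(-c4cc([C@H]5c6cc(OCc7ccccc7)c(OC)cc6C[C@@](O)(CO)[C@@H]5CO)cc(OC)c4OCc8ccccc8)c3)[C@H]2CO)cc1O | intermediate
30 | CNP0252244.1 | COc1ccc(C[C@@]2(O)CO[C@H](c3cc(OC)c(O)c(-c4cc([C@H]5c6cc(O)c(OC)cc6C[C@@](O)(CO)[C@@H]5CO)cc(OC)c4O)c3)[C@H]2CO)cc1O | target

**Summary**

Total step count: 23.
Longest linear sequence: 16 steps (steps 1–6, 8–13, 20–23).

Steps most likely to fail:

1. Step 21. The product still has its C2–H para to the free ring B phenol, so it can be oxidised a second time. DDQ may also abstract hydride from the other electron-rich benzylic positions (tetralin C4–H and C1–H2, ring A CH2), and the quinone methide may oligomerise before it closes. The fallback sets out from 26 and returns at 28. Ag2O in CH2Cl2, a surface oxidant that acts only on the free phenol, would generate the quinone methide, and methanol would quench it to the benzylic methyl ether F1 (both C2 epimers). Catalytic pyridinium 4-toluenesulfonate in CH2Cl2 would then ionise this 4-hydroxybenzylic ether, and the C5 hydroxyl would close the ring under thermodynamic control to 28, the ring A tosylate again keeping Friedel–Crafts closure off.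

2. Step 20. Once the ortho phenol of 25 is deprotonated by the base, oxidative addition at its C–Br bond becomes slow, so protodeboronation of the electron-rich boronate 18 can outrun the coupling. The fallback sets out from 24 and 18 and returns at 26. The allyl ether 24 would be coupled with 18 (Pd(OAc)2, SPhos, K3PO4, toluene/H2O, 60 °C; the bromide reacts far ahead of the tosylate) to give the allyl-protected biaryl F2. Deallylation with Pd(PPh3)4 and morpholine in THF would then give 26; any allyl loss during the coupling leads to 26 as well.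

3. Step 11. The bromine on ring C lowers the stability of the benzylic cation, so the tetrahydrofuran formed first may ionise sluggishly, and the phenolic intermediates may be oxidised further before the carbon–carbon bond forms. The fallback sets out from 12 and returns at 16. The two primary hydroxyls would be acetylated (Ac2O, pyridine) to the diacetate F3, and the allyl group removed (Pd(PPh3)4, morpholine) to give the phenol diacetate F4. Oxidation in the presence of acid (DDQ, CF3CO2H/CH2Cl2, 0 °C) would then leave no hydroxyl to capture the protonated quinone methide, so ring E attacks it directly and gives the tetralin diacetate F5. Methanolysis (K2CO3, MeOH) would return 16.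

**Further compounds**

F1 | step 21 | benzylic methyl ether of 26 at the ring B CH2 (future C2, both epimers) | COc1ccc(C[C@@](O)(CO)[C@H](CO)C(OC)c2cc(OC)c(O)c(-c3cc([C@H]4c5cc(OCc6ccccc6)c(OC)cc5C[C@@](O)(CO)[C@@H]4CO)cc(OC)c3OCc7ccccc7)c2)cc1OS(=O)(=O)c8ccc(C)cc8
F2 | step 20 | ring B O-allyl ether of 26 | COc1ccc(C[C@@](O)(CO)[C@H](CO)Cc2cc(OC)c(OCC=C)c(-c3cc([C@H]4c5cc(OCc6ccccc6)c(OC)cc5C[C@@](O)(CO)[C@@H]4CO)cc(OC)c3OCc7ccccc7)c2)cc1OS(=O)(=O)c8ccc(C)cc8
F3 | step 11 | 1,4-di-O-acetate of triol 12 | CC(=O)OC[C@H](Cc1cc(OC)c(OCC=C)c(Br)c1)[C@](O)(COC(C)=O)Cc2ccc(OCc3ccccc3)c(OC)c2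
F4 | step 11 | 1,4-di-O-acetate of bromophenol triol 13 | CC(=O)OC[C@H](Cc1cc(OC)c(O)c(Br)c1)[C@](O)(COC(C)=O)Cc2ccc(OCc3ccccc3)c(OC)c2
F5 | step 11 | di-O-acetate (both CH2OH groups) of tetralin 16 | COc1cc([C@H]2c3cc(OCc4ccccc4)c(OC)cc3C[C@@](O)(COC(C)=O)[C@@H]2COC(C)=O)cc(Br)c1O
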